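## Retrosynthetic overview

1. Stolonic acid B comes from its methyl ester. The 1,2-dioxane is the last ring formed, by a new catalyst-controlled 6-exo peroxy-Michael closure of an ε-hydroperoxy enoate (forms C3–O, sets C3).
2. The hydroperoxy enoate comes from a Wittig reaction (C2=C3) on a C3 aldehyde. Its C6–O–O unit is brought in intact by SN2 inversion of a C6 triflate with a protected hydroperoxide (sets C6).
3. The trans-THF carbinol is the first ring formed. A Z,Z-dienyl Grignard opens the terminal epoxide of a bis-epoxide (C11–C12), then the C10 hydroxyl opens the internal epoxide 5-exo (inverts C7).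
4. The bis-epoxide comes from Shi epoxidation of an E-alkene, made by Julia–Kocienski olefination (C6=C7) of a C3–C6 sulfone with a C7–C11 epoxy aldehyde. C10 comes from (S)-1,2-epoxy-5-hexene.
5. The Z,Z-diene chain (C12–C26) comes from a Cadiot–Chodkiewicz diyne reduced with Zn(Cu/Ag).

Assumption: the SMILES is read as (3S,6S,7S,10R), 19Z,21Z (C1 = CO2H; trans-THF, threo C6/C7, trans-dioxane; this numbering is used below), and 3, 7, 10 and the D-fructose-derived Shi ketone are taken as catalogue items.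

## Route

**Step 1**
Reactants: 1 hex-1-yne
Product: 2 1-bromohex-1-yne
Conditions: NBS (1.1 equiv), AgNO3 (10 mol %), acetone, rt
Reagents that add atoms: N-bromosuccinimide O=C1CCC(=O)N1Br
Why: Silver-catalysed electrophilic bromination of the terminal alkyne C–H gives the haloalkyne partner for a Cadiot–Chodkiewicz coupling.

**Step 2**
Reactants: 2 1-bromohex-1-yne; 3 non-8-yn-1-ol
Product: 4 pentadeca-8,10-diyn-1-ol
Conditions: CuCl (5 mol %), NH2OH·HCl (cat.), 30% aq n-BuNH2, Et2O, 0 °C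
Reagents that add atoms: none
Why: In the Cadiot–Chodkiewicz coupling the copper(I) acetylide of 3 couples selectively with the bromoalkyne to form C20–C21 as an unsymmetrical 1,3-diyne, and the free alcohol is inert.

**Step 3**
Reactants: 4 pentadeca-8,10-diyn-1-ol
Product: 5 (8Z,10Z)-pentadeca-8,10-dien-1-ol
Conditions: Zn(Cu/Ag) [Zn dust, Cu(OAc)2, AgNO3], MeOH–H2O 1:1, 40 °C
Reagents that add atoms: none
Why: The Boland-type activated-zinc reduction adds hydrogen cis to conjugated triple bonds only and stops at the diene, which sets both Z double bonds (C19=C20, C21=C22).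

**Step 4**
Reactants: 5 (8Z,10Z)-pentadeca-8,10-dien-1-ol
Product: 6 (5Z,7Z)-15-bromopentadeca-5,7-diene
Conditions: CBr4, PPh3, CH2Cl2, 0 °C
Reagents that add atoms: carbon tetrabromide BrC(Br)(Br)Br
Why: The Appel reaction converts the primary alcohol to the bromide under neutral conditions that do not isomerise the Z,Z-diene.

**Step 5**
Reactants: 7 4-[(tert-butyldiphenylsilyl)oxy]butan-1-ol
Product: 8 5-({4-[(tert-butyldiphenylsilyl)oxy]butyl}sulfanyl)-1-phenyl-1H-tetrazole
Conditions: 1-phenyl-1H-tetrazole-5-thiol, PPh3, DIAD, THF, 0 °C to rt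
Reagents that add atoms: 1-phenyl-1H-tetrazole-5-thiol Sc1nnnn1-c1ccccc1
Why: Mitsunobu thioetherification of an unhindered primary alcohol with the acidic heteroaryl thiol is fast and leaves the silyl ether alone.

**Step 6**
Reactants: 8 5-({4-[(tert-butyldiphenylsilyl)oxy]butyl}sulfanyl)-1-phenyl-1H-tetrazole
Product: 9 5-({4-[(tert-butyldiphenylsilyl)oxy]butyl}sulfonyl)-1-phenyl-1H-tetrazole
Conditions: (NH4)6Mo7O24·4H2O (10 mol %), 30% H2O2, EtOH, 0 °C to rt
Reagents that add atoms: hydrogen peroxide OO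
Why: Molybdate-catalysed sulfide-to-sulfone oxidation is the standard entry to PT-sulfones and spares the TBDPS ether.

**Step 7**
Reactants: 10 (2S)-2-(but-3-en-1-yl)oxirane
Product: 12 3-[(2S)-oxiran-2-yl]propanal, via secondary ozonide 11 (not isolated)
Conditions: O3, CH2Cl2, −78 °C; then PPh3, −78 °C to rt; short silica plug, used at once
Reagents that add atoms: ozone [O-][O+]=O
Why: Ozonolysis (Criegee mechanism) cleaves the only C=C, and reduction of the ozonide with PPh3 gives the C7 aldehyde without an aqueous work-up, leaving the epoxide and C10 untouched.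

**Step 8**
Reactants: 9 5-({4-[(tert-butyldiphenylsilyl)oxy]butyl}sulfonyl)-1-phenyl-1H-tetrazole; 12 3-[(2S)-oxiran-2-yl]propanal
Product: 14 tert-butyl({(4E)-7-[(2S)-oxiran-2-yl]hept-4-en-1-yl}oxy)diphenylsilane, via potassiated sulfone 13 (not isolated)
Conditions: KHMDS, DME, −60 °C, 30 min; then 12, −60 °C to rt; H2O quench
Reagents that add atoms: none
Why: In the Julia–Kocienski olefination, addition of the potassiated PT-sulfone, Smiles transfer of the tetrazole and anti-elimination give the E C6=C7 alkene (typically >10:1 with K+/DME) at a temperature where the terminal epoxide is not attacked.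

**Step 9**
Reactants: 14 tert-butyl({(4E)-7-[(2S)-oxiran-2-yl]hept-4-en-1-yl}oxy)diphenylsilane
Product: 15 tert-butyl(3-{(2R,3R)-3-[2-((2S)-oxiran-2-yl)ethyl]oxiran-2-yl}propoxy)diphenylsilane
Conditions: D-fructose-derived Shi ketone (30 mol %), Oxone, K2CO3, Bu4NHSO4 (cat.), Na2B4O7/Na2EDTA buffer, MeCN–DMM, 0 °C
Reagents that add atoms: potassium peroxymonosulfate (Oxone) [K+].[O-]S(=O)(=O)OO
Why: In the Shi asymmetric epoxidation the chiral dioxirane attacks the only alkene through the spiro transition state that gives (R,R)-epoxides from E-dialkyl alkenes, setting C6 (R) and C7 (R) under reagent control while the basic buffer spares the terminal epoxide.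

**Step 10**
Reactants: 6 (5Z,7Z)-15-bromopentadeca-5,7-diene; 15 tert-butyl(3-{(2R,3R)-3-[2-((2S)-oxiran-2-yl)ethyl]oxiran-2-yl}propoxy)diphenylsilane
Product: 18 (1R)-4-[(tert-butyldiphenylsilyl)oxy]-1-{(2S,5R)-5-[(9Z,11Z)-hexadeca-9,11-dien-1-yl]oxolan-2-yl}butan-1-ol, via Grignard reagent 16 (not isolated), via epoxy alcohol 17 (not isolated)
Conditions: 6, Mg, THF, rt; CuI (10 mol %), 15, THF, −40 to −10 °C; sat. NH4Cl; crude in CH2Cl2, CSA (10 mol %), 0 °C
Reagents that add atoms: none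
Why: Copper-catalysed Grignard opening occurs only at the unhindered CH2 (C11) of the monosubstituted epoxide, so C10 is untouched (R by CIP in the product), and the acid-catalysed 5-exo-tet opening of the internal epoxide by the C10 hydroxyl then inverts C7 (R to S) and retains C6 (R), giving the 2,5-trans THF with an erythro carbinol.

**Step 11**
Reactants: 18 (1R)-4-[(tert-butyldiphenylsilyl)oxy]-1-{(2S,5R)-5-[(9Z,11Z)-hexadeca-9,11-dien-1-yl]oxolan-2-yl}butan-1-ol
Product: 19 (1R)-4-[(tert-butyldiphenylsilyl)oxy]-1-{(2S,5R)-5-[(9Z,11Z)-hexadeca-9,11-dien-1-yl]oxolan-2-yl}butyl trifluoromethanesulfonate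
Conditions: Tf2O (1.2 equiv), 2,6-lutidine (2 equiv), CH2Cl2, −78 to −40 °C; cold wash, used at once
Reagents that add atoms: trifluoromethanesulfonic anhydride O=S(=O)(OS(=O)(=O)C(F)(F)F)C(F)(F)F
Why: O-sulfonylation (triflate formation) leaves the C6–O bond and (6R) untouched, and the inductive pull of the ring oxygen plus the bulky, weakly nucleophilic TBDPS ether suppress ionisation and five-ring participation at low temperature.

**Step 12**
Reactants: 20 2,3-dimethylbut-2-ene
Product: 22 2-hydroperoxy-2-methoxypropane, via acetone O-oxide 21 (not isolated)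
Conditions: O3, MeOH–CH2Cl2, −78 °C; concentrate cold
Reagents that add atoms: ozone [O-][O+]=O; methanol CO
Why: In ozonolysis in a participating solvent, the Criegee carbonyl oxide is trapped by methanol to give the acid-removable, mono-protected form of H2O2.

**Step 13**
Reactants: 19 (1R)-4-[(tert-butyldiphenylsilyl)oxy]-1-{(2S,5R)-5-[(9Z,11Z)-hexadeca-9,11-dien-1-yl]oxolan-2-yl}butyl trifluoromethanesulfonate; 22 2-hydroperoxy-2-methoxypropane
Product: 24 tert-butyl{(4S)-4-{(2S,5R)-5-[(9Z,11Z)-hexadeca-9,11-dien-1-yl]oxolan-2-yl}-4-[(2-methoxypropan-2-yl)peroxy]butoxy}diphenylsilane, via potassium peroxide salt 23 (not isolated)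
Conditions: 22 (2 equiv), KOtBu (1.9 equiv), THF, 0 °C; then 19, −20 to 0 °C
Reagents that add atoms: none
Why: SN2 alkylation of the α-effect peroxide anion proceeds with clean inversion, turning the (6R)-triflate into the (6S)-peroxide (threo to C7), and the perketal guarantees mono-alkylation and masks the O–O–H for the next steps.

**Step 14**
Reactants: 24 tert-butyl{(4S)-4-{(2S,5R)-5-[(9Z,11Z)-hexadeca-9,11-dien-1-yl]oxolan-2-yl}-4-[(2-methoxypropan-2-yl)peroxy]butoxy}diphenylsilane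
Product: 25 (4S)-4-{(2S,5R)-5-[(9Z,11Z)-hexadeca-9,11-dien-1-yl]oxolan-2-yl}-4-[(2-methoxypropan-2-yl)peroxy]butan-1-ol
Conditions: TBAF/AcOH (1:1, 3 equiv), THF, rt
Reagents that add atoms: none
Why: Fluoride desilylation is buffered with AcOH so that neither base-induced Kornblum–DeLaMare cleavage of the secondary peroxide nor acid cleavage of the perketal occurs.

**Step 15**
Reactants: 25 (4S)-4-{(2S,5R)-5-[(9Z,11Z)-hexadeca-9,11-dien-1-yl]oxolan-2-yl}-4-[(2-methoxypropan-2-yl)peroxy]butan-1-ol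
Product: 26 (4S)-4-{(2S,5R)-5-[(9Z,11Z)-hexadeca-9,11-dien-1-yl]oxolan-2-yl}-4-[(2-methoxypropan-2-yl)peroxy]butanal
Conditions: Dess–Martin periodinane, NaHCO3, CH2Cl2, 0 °C to rt
Reagents that add atoms: none
Why: Dess–Martin oxidation under bicarbonate buffer stops at the C3 aldehyde and tolerates the peroxide, perketal and diene.

**Step 16**
Reactants: 26 (4S)-4-{(2S,5R)-5-[(9Z,11Z)-hexadeca-9,11-dien-1-yl]oxolan-2-yl}-4-[(2-methoxypropan-2-yl)peroxy]butanal; 27 methyl (triphenyl-λ5-phosphanylidene)acetate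
Product: 28 methyl (2E,6S)-6-{(2S,5R)-5-[(9Z,11Z)-hexadeca-9,11-dien-1-yl]oxolan-2-yl}-6-[(2-methoxypropan-2-yl)peroxy]hex-2-enoate
Conditions: 27 (1.3 equiv), CH2Cl2, rt
Reagents that add atoms: none
Why: Wittig olefination with the stabilised ylide forms C2=C3 as the E-enoate (>95:5) under neutral conditions to which dialkyl peroxides are inert.

**Step 17**
Reactants: 28 methyl (2E,6S)-6-{(2S,5R)-5-[(9Z,11Z)-hexadeca-9,11-dien-1-yl]oxolan-2-yl}-6-[(2-methoxypropan-2-yl)peroxy]hex-2-enoate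
Product: 29 methyl (2E,6S)-6-hydroperoxy-6-{(2S,5R)-5-[(9Z,11Z)-hexadeca-9,11-dien-1-yl]oxolan-2-yl}hex-2-enoate
Conditions: AcOH–THF–H2O (4:2:1), rt
Reagents that add atoms: none
Why: Mild acid hydrolysis of the monoperoxyketal cleaves at the ketal carbon, so C6–O, O–O and (6S) are untouched, and the freed hydroperoxide does not add to the enoate without base.

**Step 18**
Reactants: 29 methyl (2E,6S)-6-hydroperoxy-6-{(2S,5R)-5-[(9Z,11Z)-hexadeca-9,11-dien-1-yl]oxolan-2-yl}hex-2-enoate
Product: 30 methyl 2-[(3S,6S)-6-{(2S,5R)-5-[(9Z,11Z)-hexadeca-9,11-dien-1-yl]oxolan-2-yl}-1,2-dioxan-3-yl]acetate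
Conditions: tert-leucine-derived urea–iminophosphorane ArNHC(O)NH–CH(tBu)CH2–N=P(4-MeOC6H4)3, Ar = 3,5-(CF3)2C6H3 (10 mol %, the enantiomer matched to the substrate), toluene, −20 to 0 °C
Reagents that add atoms: none
Why: Proposed new method: a catalyst-controlled 6-exo-trig peroxy-Michael cyclisation, in which the iminophosphorane reversibly deprotonates the OOH group (about four pKa units more acidic than the alcohols such superbases already activate) while the urea N–H pair binds the ester carbonyl, so the chiral contact ion pair closes through a chair-like transition state with the C6 substituent and the enoate both equatorial and the peroxy oxygen adds to the Si face of C3 to set (3S), the 3,6-trans isomer that is also the thermodynamic one, so reversible background only reinforces it; protonation of the ester enolate by the iminophosphonium N–H inside the ion pair should outrun Weitz–Scheffer O–O cleavage to an epoxide, and a urea replaces the usual thiourea because thioureas reduce peroxides; the closest known reaction types are the bifunctional-iminophosphorane-catalysed enantioselective intramolecular oxa-Michael addition of alcohols to α,β-unsaturated esters and the achiral amine-promoted, poorly selective hydroperoxide–enoate cyclisation.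

**Step 19**
Reactants: 30 methyl 2-[(3S,6S)-6-{(2S,5R)-5-[(9Z,11Z)-hexadeca-9,11-dien-1-yl]oxolan-2-yl}-1,2-dioxan-3-yl]acetate
Product: 32 stolonic acid B, via lithium carboxylate 31 (not isolated)
Conditions: LiOH·H2O (3 equiv), THF–H2O 3:1, 0 °C; then 1 M HCl to pH 4, 0 °C
Reagents that add atoms: lithium hydroxide [Li+].[OH-]
Why: Saponification (BAc2) of the unhindered methyl ester is about three orders of magnitude faster than α-deprotonation, so retro-Michael ring opening and C3 epimerisation do not compete at 0 °C, and mild acidification frees the acid.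

## Compound list

1 | hex-1-yne | CCCCC#C | starting material
2 | 1-bromohex-1-yne | CCCCC#CBr | intermediate
3 | non-8-yn-1-ol | C#CCCCCCCCO | starting material
4 | pentadeca-8,10-diyn-1-ol | CCCCC#CC#CCCCCCCCO | intermediate
5 | (8Z,10Z)-pentadeca-8,10-dien-1-ol | CCCC/C=C\C=C/CCCCCCCO | intermediate
6 | (5Z,7Z)-15-bromopentadeca-5,7-diene | CCCC/C=C\C=C/CCCCCCCBr | intermediate
7 | 4-[(tert-butyldiphenylsilyl)oxy]butan-1-ol | CC(C)(C)[Si](OCCCCO)(c1ccccc1)c1ccccc1 | starting material
8 | 5-({4-[(tert-butyldiphenylsilyl)oxy]butyl}sulfanyl)-1-phenyl-1H-tetrazole | CC(C)(C)[Si](OCCCCSc1nnnn1-c1ccccc1)(c1ccccc1)c1ccccc1 | intermediate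
9 | 5-({4-[(tert-butyldiphenylsilyl)oxy]butyl}sulfonyl)-1-phenyl-1H-tetrazole | CC(C)(C)[Si](OCCCCS(=O)(=O)c1nnnn1-c1ccccc1)(c1ccccc1)c1ccccc1 | intermediate
10 | (2S)-2-(but-3-en-1-yl)oxirane, (S)-1,2-epoxy-5-hexene | C=CCC[C@H]1CO1 | starting material
11 | 3-{2-[(2S)-oxiran-2-yl]ethyl}-1,2,4-trioxolane (secondary ozonide, epimers at the trioxolane carbon, formed in situ) | C1OC(CC[C@H]2CO2)OO1 | intermediate
12 | 3-[(2S)-oxiran-2-yl]propanal | O=CCC[C@H]1CO1 | intermediate
13 | potassium α-sulfonyl carbanion of 9 (formed in situ) | [K+].CC(C)(C)[Si](OCCC[CH-]S(=O)(=O)c1nnnn1-c1ccccc1)(c1ccccc1)c1ccccc1 | intermediate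
14 | tert-butyl({(4E)-7-[(2S)-oxiran-2-yl]hept-4-en-1-yl}oxy)diphenylsilane | CC(C)(C)[Si](OCCC/C=C/CC[C@H]1CO1)(c1ccccc1)c1ccccc1 | intermediate
15 | tert-butyl(3-{(2R,3R)-3-[2-((2S)-oxiran-2-yl)ethyl]oxiran-2-yl}propoxy)diphenylsilane | CC(C)(C)[Si](OCCC[C@H]1O[C@@H]1CC[C@H]1CO1)(c1ccccc1)c1ccccc1 | intermediate
16 | [(8Z,10Z)-pentadeca-8,10-dien-1-yl]magnesium bromide (formed in situ) | CCCC/C=C\C=C/CCCCCCC[Mg]Br | intermediate
17 | (3R,12Z,14Z)-1-[(2R,3R)-3-{3-[(tert-butyldiphenylsilyl)oxy]propyl}oxiran-2-yl]nonadeca-12,14-dien-3-ol (crude, not purified) | CCCC/C=C\C=C/CCCCCCCC[C@@H](O)CC[C@H]1O[C@@H]1CCCO[Si](c1ccccc1)(c1ccccc1)C(C)(C)C | intermediate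
18 | (1R)-4-[(tert-butyldiphenylsilyl)oxy]-1-{(2S,5R)-5-[(9Z,11Z)-hexadeca-9,11-dien-1-yl]oxolan-2-yl}butan-1-ol | CCCC/C=C\C=C/CCCCCCCC[C@@H]1CC[C@@H]([C@H](O)CCCO[Si](c2ccccc2)(c2ccccc2)C(C)(C)C)O1 | intermediate
19 | (1R)-triflate of 18 | CCCC/C=C\C=C/CCCCCCCC[C@@H]1CC[C@@H]([C@H](OS(=O)(=O)C(F)(F)F)CCCO[Si](c2ccccc2)(c2ccccc2)C(C)(C)C)O1 | intermediate
20 | 2,3-dimethylbut-2-ene | CC(C)=C(C)C | starting material
21 | acetone O-oxide (carbonyl oxide, formed in situ) | CC(C)=[O+][O-] | intermediate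
22 | 2-hydroperoxy-2-methoxypropane | COC(C)(C)OO | intermediate
23 | potassium 2-methoxypropan-2-yl peroxide (formed in situ) | [K+].COC(C)(C)O[O-] | intermediate
24 | tert-butyl{(4S)-4-{(2S,5R)-5-[(9Z,11Z)-hexadeca-9,11-dien-1-yl]oxolan-2-yl}-4-[(2-methoxypropan-2-yl)peroxy]butoxy}diphenylsilane | CCCC/C=C\C=C/CCCCCCCC[C@@H]1CC[C@@H]([C@@H](OOC(C)(C)OC)CCCO[Si](c2ccccc2)(c2ccccc2)C(C)(C)C)O1 | intermediate
25 | (4S)-4-{(2S,5R)-5-[(9Z,11Z)-hexadeca-9,11-dien-1-yl]oxolan-2-yl}-4-[(2-methoxypropan-2-yl)peroxy]butan-1-ol | CCCC/C=C\C=C/CCCCCCCC[C@@H]1CC[C@@H]([C@@H](OOC(C)(C)OC)CCCO)O1 | intermediate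
26 | (4S)-4-{(2S,5R)-5-[(9Z,11Z)-hexadeca-9,11-dien-1-yl]oxolan-2-yl}-4-[(2-methoxypropan-2-yl)peroxy]butanal | CCCC/C=C\C=C/CCCCCCCC[C@@H]1CC[C@@H]([C@@H](OOC(C)(C)OC)CCC=O)O1 | intermediate
27 | methyl (triphenyl-λ5-phosphanylidene)acetate | COC(=O)C=P(c1ccccc1)(c1ccccc1)c1ccccc1 | starting material
28 | methyl (2E,6S)-6-{(2S,5R)-5-[(9Z,11Z)-hexadeca-9,11-dien-1-yl]oxolan-2-yl}-6-[(2-methoxypropan-2-yl)peroxy]hex-2-enoate | CCCC/C=C\C=C/CCCCCCCC[C@@H]1CC[C@@H]([C@@H](OOC(C)(C)OC)CC/C=C/C(=O)OC)O1 | intermediate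
29 | methyl (2E,6S)-6-hydroperoxy-6-{(2S,5R)-5-[(9Z,11Z)-hexadeca-9,11-dien-1-yl]oxolan-2-yl}hex-2-enoate | CCCC/C=C\C=C/CCCCCCCC[C@@H]1CC[C@@H]([C@@H](OO)CC/C=C/C(=O)OC)O1 | intermediate
30 | methyl 2-[(3S,6S)-6-{(2S,5R)-5-[(9Z,11Z)-hexadeca-9,11-dien-1-yl]oxolan-2-yl}-1,2-dioxan-3-yl]acetate | CCCC/C=C\C=C/CCCCCCCC[C@@H]1CC[C@@H]([C@@H]2CC[C@@H](CC(=O)OC)OO2)O1 | intermediate
31 | lithium salt of stolonic acid B (formed in situ) | [Li+].CCCC/C=C\C=C/CCCCCCCC[C@@H]1CC[C@@H]([C@@H]2CC[C@@H](CC(=O)[O-])OO2)O1 | intermediate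
32 | stolonic acid B, 2-[(3S,6S)-6-{(2S,5R)-5-[(9Z,11Z)-hexadeca-9,11-dien-1-yl]oxolan-2-yl}-1,2-dioxan-3-yl]acetic acid | CCCC/C=C\C=C/CCCCCCCC[C@@H]1CC[C@@H]([C@@H]2CC[C@@H](CC(=O)O)OO2)O1 | target

## Step count

Total step count: 19.
Longest linear sequence: 13 steps (7 → 8 → 9 → 14 → 15 → 18 → 19 → 24 → 25 → 26 → 28 → 29 → 30 → 32). The branch from 1 is equally long.

## Three steps most likely to fail

**Step 18 (the proposed new reaction).** The risks are slow turnover, base-induced peroxide cleavage, or too little catalyst control. The fallback sets out from 29 and comes back at 30. It gives up kinetic catalyst control for substrate-based thermodynamic control, using the known amine-promoted hydroperoxide–enoate conjugate addition. Compound 29 is stirred with Et2NH (0.5 equiv) in CF3CH2OH at rt until the reversible cyclisation has equilibrated toward the diequatorial 3,6-trans dioxane 30. The minor 3,6-cis epimer, methyl 2-[(3R,6S)-6-{(2S,5R)-5-[(9Z,11Z)-hexadeca-9,11-dien-1-yl]oxolan-2-yl}-1,2-dioxan-3-yl]acetate F1, is separated by chromatography. It is then resubmitted to the same conditions, where retro-Michael/Michael recycling converts it to 30.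

**Step 13 (intermolecular SN2 at the hindered, β-oxygenated C6).** The risks are elimination, ether participation and triflate lability. The fallback sets out from 18 and comes back at 30. It forms the C6–O bond intramolecularly and builds C2–C3 afterwards.
- 18 is mesylated (MsCl, Et3N) to the stable C6 mesylate F2.
- F2 is desilylated (TBAF/AcOH) to the mesyloxy alcohol F3, which is oxidised (Dess–Martin periodinane) to the mesyloxy aldehyde F4.
- Ethereal H2O2 in MeOH with catalytic acid gives the 1-hydroperoxy-1-methoxy acetal F5 (C3 epimers).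
- The peroxide anion of F5 (KOtBu, 18-crown-6, toluene, 0 °C) displaces the mesylate in a 6-exo-tet closure with inversion, giving the (6S)-3-methoxy-1,2-dioxane F6.
- TMSOTf-catalysed substitution through the cyclic peroxycarbenium ion with 1-methoxy-1-(trimethylsilyloxy)ethene installs the acetate arm as a mixture of 30 and the cis epimer F1. This mixture is funnelled to 30 by the amine equilibration described for step 18.

**Step 10 (chemoselective opening of one of two epoxides, then cyclisation).** The risks are halohydrin formation and attack at the internal epoxide. The fallback sets out from 4 and 14 and comes back at 18. It reverses the order of events, coupling first and epoxidising afterwards, with the diene masked as the diyne.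
- 4 is converted (CBr4, PPh3) to 15-bromopentadeca-5,7-diyne F7 and then to its Grignard reagent F8.
- CuI-catalysed opening of the single epoxide of 14 gives the (8R)-alkenol F9.
- The diyne is inert to the Shi dioxirane, so epoxidation gives the epoxy alcohol F10, which closes with CSA to the THF carbinol with a diyne chain F11.
- Zn(Cu/Ag) in MeOH–H2O then unmasks the Z,Z-diene to give 18.

## Further compounds

F1 | step 18 | methyl 2-[(3R,6S)-6-{(2S,5R)-5-[(9Z,11Z)-hexadeca-9,11-dien-1-yl]oxolan-2-yl}-1,2-dioxan-3-yl]acetate (3,6-cis epimer of 30) | CCCC/C=C\C=C/CCCCCCCC[C@@H]1CC[C@@H]([C@@H]2CC[C@H](CC(=O)OC)OO2)O1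
F2 | step 13 | (1R)-4-[(tert-butyldiphenylsilyl)oxy]-1-{(2S,5R)-5-[(9Z,11Z)-hexadeca-9,11-dien-1-yl]oxolan-2-yl}butyl methanesulfonate | CCCC/C=C\C=C/CCCCCCCC[C@@H]1CC[C@@H]([C@H](OS(C)(=O)=O)CCCO[Si](c2ccccc2)(c2ccccc2)C(C)(C)C)O1
F3 | step 13 | (1R)-1-{(2S,5R)-5-[(9Z,11Z)-hexadeca-9,11-dien-1-yl]oxolan-2-yl}-4-hydroxybutyl methanesulfonate | CCCC/C=C\C=C/CCCCCCCC[C@@H]1CC[C@@H]([C@H](OS(C)(=O)=O)CCCO)O1
F4 | step 13 | (1R)-1-{(2S,5R)-5-[(9Z,11Z)-hexadeca-9,11-dien-1-yl]oxolan-2-yl}-4-oxobutyl methanesulfonate | CCCC/C=C\C=C/CCCCCCCC[C@@H]1CC[C@@H]([C@H](OS(C)(=O)=O)CCC=O)O1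
F5 | step 13 | (1R)-1-{(2S,5R)-5-[(9Z,11Z)-hexadeca-9,11-dien-1-yl]oxolan-2-yl}-4-hydroperoxy-4-methoxybutyl methanesulfonate (epimers at the acetal carbon) | CCCC/C=C\C=C/CCCCCCCC[C@@H]1CC[C@@H]([C@H](OS(C)(=O)=O)CCC(OC)OO)O1
F6 | step 13 | (6S)-6-{(2S,5R)-5-[(9Z,11Z)-hexadeca-9,11-dien-1-yl]oxolan-2-yl}-3-methoxy-1,2-dioxane (epimers at C3) | CCCC/C=C\C=C/CCCCCCCC[C@@H]1CC[C@@H]([C@@H]2CCC(OC)OO2)O1
F7 | step 10 | 15-bromopentadeca-5,7-diyne | CCCCC#CC#CCCCCCCCBr
F8 | step 10 | (pentadeca-8,10-diyn-1-yl)magnesium bromide | CCCCC#CC#CCCCCCCC[Mg]Br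
F9 | step 10 | (4E,8R)-1-[(tert-butyldiphenylsilyl)oxy]tetracos-4-ene-17,19-diyn-8-ol | CCCCC#CC#CCCCCCCCC[C@@H](O)CC/C=C/CCCO[Si](c1ccccc1)(c1ccccc1)C(C)(C)C
F10 | step 10 | (3R)-1-[(2R,3R)-3-{3-[(tert-butyldiphenylsilyl)oxy]propyl}oxiran-2-yl]nonadeca-12,14-diyn-3-ol | CCCCC#CC#CCCCCCCCC[C@@H](O)CC[C@H]1O[C@@H]1CCCO[Si](c1ccccc1)(c1ccccc1)C(C)(C)C
F11 | step 10 | (1R)-4-[(tert-butyldiphenylsilyl)oxy]-1-[(2S,5R)-5-(hexadeca-9,11-diyn-1-yl)oxolan-2-yl]butan-1-ol | CCCCC#CC#CCCCCCCCC[C@@H]1CC[C@@H]([C@H](O)CCCO[Si](c2ccccc2)(c2ccccc2)C(C)(C)C)O1
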